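## The problem

The target is fisetinidol-(4α→8)-afzelechin. It consists of a 5-deoxy flavan-3-ol (upper unit: benzo ring A, catechol ring B, pyran ring C) whose C4 is bonded to C8 of an afzelechin (lower unit: benzo ring D, 4-hydroxyphenyl ring E, pyran ring F). It has five stereocentres: (2R,3S,4S), all-trans, in the upper unit and (2R,3S), trans, in the lower unit. Within each unit the centres are contiguous and can be related to one another, through alkene geometry and ring-face relationships above and through 1,2-induction from C3 to C2 below. The two sets are separated by the rotating C4–C8 bond, so neither can be relied on to control the other, and each unit needs its own source of absolute configuration. Ring D is a pentasubstituted phloroglucinol ring in which C6 and C8 are both nucleophilic, so the position of the interflavan bond should be fixed by construction and not by electrophilic substitution. The seven phenols, among them the catechol of ring B, are sensitive to air and base, and the benzylic C2–O1 ethers and the doubly benzylic C4–C8 bond are sensitive to acid. The phenols therefore travel as benzyl ethers and are released last under neutral conditions. The enabling feature is in ring D: the pyran oxygen O1 sits on C8a, the interflavan carbon on the neighbouring C8, and C8 in turn adjoins the C7 oxygen. C8a and C8 are thus the two carbons of a 3-alkoxyaryne, which by its innate polarity takes a nucleophile (O1) at the distal carbon and leaves a carbanion for an electrophile (upper C4) at the proximal one.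

## Retrosynthesis

**Target 30 to the protected dimer 28.** Seven O–benzyl bonds and one O–acetyl bond are cut. Hydrogenolysis of 29 over Pd(OH)2/C is the neutral release that the free polyphenol needs. The acetate of 28 is removed first by methanolysis, while every phenol is still protected against base.

**28 to phenol carbinol 21 and enol acetate 26.** The O1–C2 and C3–C4 bonds of ring C are cut, a [4+2] cycloaddition of the o-quinone methide 27 derived from 21 with the E-alkene 26.
- Cutting C4–C8 at this stage instead would bring back the C6/C8 problem of ring D and would require a separate fisetinidol electrophile.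
- This cut creates all three upper stereocentres at once from an achiral alkene and a carbinol whose own configuration is erased in 27.
- The forward reaction must show styrene-type regiochemistry (the acetoxy-bearing carbon to C4, the phenolic oxygen to the benzylic carbon), endo approach of ring B, and facial control by a chiral Brønsted acid.

**21 to carbinol 20, and 20 to bromo alcohol 15 and aldehyde 17.** Allyl removal leads back to 20. An allyl ether is preferred to an acetal, because acid would ionise the diarylcarbinol, and to a silyl ether, which could migrate to the new alkoxide. In 20 the C8–C4 bond and the C8a–O1 bond are cut together.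
- The alkoxide of 15 closes ring F on the C8–C8a aryne 18, and the C8 aryllithium 19 adds to 17.
- Against a Friedel–Crafts union at C8, the bromine atom of 15 fixes the regiochemistry.
- Against a closure of ring F by displacement at C2, no bond to a stereocentre is touched.
- The precursor 15 is acyclic with two stereocentres, and 17 is a simple benzaldehyde.
- The forward reaction must add the alkoxide at C8a and keep the aryllithium alive until the aldehyde arrives.

**15 to ketone 14, and 14 to Weinreb amide 11 and aryl bromide 12.** The C2 carbinol centre is traced to the ketone, and the C2–ring E bond to the Grignard reagent 13 (from 12) and 11.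
- Chelation-controlled reduction of the α-benzyloxy ketone gives the anti (erythro) alcohol, which is the one that becomes the 2,3-trans chroman when ring F closes with retention.
- Asymmetric dihydroxylation of an E-1,3-diarylpropene would give the syn diol, which suits only closures with inversion, so it is not used.

**11 to imide 10, and 10 to glycolyl imide 8 and benzyl bromide 5.** The C3–C4 bond is cut. Alkylation of the sodium enolate 9 of 8 sets C3, the only lower-unit centre that needs an external controller. Imide 8 comes from oxazolidinone 6 and acid chloride 7.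

**5 back to 5-bromoresorcinol 1.** Bromide 5 comes from alcohol 4, aldehyde 3 and dibenzyl ether 2. The Vilsmeier formylation of 2 places the one-carbon unit ortho to bromine, so the bromine ends up on the future C8a with a single ortho hydrogen, the future C8–H.

**Side fragments.** Aldehyde 17 is the allyl ether of commercial 16. Enol acetate 26 is made with defined E geometry from aldehyde 22 and bis(boronate) 23 through alkenylboronate 24 and trifluoroborate 25.

## Roads not taken

**Alternative 1:** Ring D itself is disconnected (C8–C8a and C6–C7, with C4a–C8a closing in the same cascade) by a Danheiser benzannulation.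
- Forward step: heating the siloxyalkyne A2, which carries the finished upper unit on its C4, with the cyclobutenone A3, which carries the lower side chain as an acetonide, should give the phenol A1 through vinylketene [2+2], ring opening and six-electron electrocyclisation.
- Merits: the substitution pattern of ring D is fixed beyond doubt, and the upper unit arrives with its three stereocentres already in place. The plan therefore does not depend on an untested asymmetric cycloaddition; in this respect it is the safer road.
- Weak points: both partners are late-stage, multi-step compounds. A2 needs a flavan-4-yl alkyne converted into a siloxyalkyne, and A3 is a 4-substituted 3-alkoxycyclobutenone. The cascade runs hot in the presence of an ionisable flavan C4. After it, A1 still needs acetonide cleavage, closure of ring F by displacement at benzylic C2 with inversion, and exchange of the silyl ether.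
- Comparison: the chosen plan also fixes the ring D pattern by construction, through the position of bromine, and does so from simple fragments while forming ring F and the interflavan bond in one operation. What it has to set against the stereochemical security of A1 is its shorter fragment syntheses and a fallback for the cycloaddition.

**Alternative 2:** The C3=C4 bond of the upper ring C is cut.
- Forward step: the second-generation Grubbs catalyst RuCl2(H2IMes)(PCy3)(=CHPh) would close the diene A5 to the 4-aryl-2H-chromene A4. Hydroboration–oxidation anti to the C2 aryl group would then set C3 and C4.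
- Merits: every reaction type is established, and the upper stereocentres are relayed from a single C2 centre by substrate control. That is a more predictable basis than a catalyst working against the resident chirality of the lower unit; here this road is better.
- Weak points: A5 contains a 1,1-diarylethene whose ring D aryl group is di-ortho-substituted and a branched benzylic allyl aryl ether that ionises and rearranges easily. The metathesis must form a hindered trisubstituted, doubly aryl-conjugated alkene, and the hydroboration meets the same hindrance. The road also still needs the C8-functionalised lower unit, so it solves none of the ring D problem and adds several steps.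
- Comparison: the chosen plan sets against the relay of A4 a one-step construction of ring C and a shorter end-game.

**Alternative 3:** The C4–C4a bond of the lower unit is cut.
- Forward step: a mild Lewis acid such as BF3·OEt2 would activate the terminal epoxide of the aryl ether A7. Ring D would attack the epoxide CH2 through C4a, closing ring F and releasing the lower 3-hydroxyl in A6.
- Merits: the interflavan bond and the upper unit can come from classical flavan-4-cation chemistry, no organolithium step is needed, and the lower 3-hydroxyl needs no protecting group. In these respects the road is simpler than the chosen one.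
- Weak points: five-membered closure at the internal epoxide carbon competes with the desired six-membered one. The free C6 position of ring D invites intermolecular alkylation. The benzylic C2–O aryl ether and the C4–C8 bond are both exposed to the Lewis acid. The aryl ether bond of A7 joins a benzylic, epoxide-bearing carbon to a phenolic oxygen flanked by the bulky upper unit, and forming it with defined configuration is itself a hard step.
- Comparison: the chosen plan closes ring F under base, with retention and with only one possible ring size, and that is what it sets against the simpler reagents of this road.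

Key step: step 11

Assumption: the N-triflylphosphoramide of step 16 is taken as the enantiomer that delivers the (2R,3S,4S) adduct; the sense of induction on this substrate is not known in advance.

## Route

Step 1
Reactants: 1 5-bromoresorcinol
Product: 2 1,3-bis(benzyloxy)-5-bromobenzene
Conditions: BnBr, K2CO3, DMF, 60 °C
Reagents that add atoms: benzyl bromide, BrCc1ccccc1
Why: Williamson etherification of both phenols; the benzyl ethers are the permanent protecting groups removed in the last step.

Step 2
Reactants: 2 1,3-bis(benzyloxy)-5-bromobenzene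
Product: 3 2,4-bis(benzyloxy)-6-bromobenzaldehyde
Conditions: POCl3, DMF, 0 → 80 °C; then aq NaOAc
Reagents that add atoms: N,N-dimethylformamide, CN(C)C=O; water, O
Why: Vilsmeier–Haack formylation; the carbon ortho to bromine is para to one ether and ortho to the other and is less hindered than the carbon between the two ethers, the regiochemistry established for 3,5-dialkoxybromobenzenes.

Step 3
Reactants: 3 2,4-bis(benzyloxy)-6-bromobenzaldehyde
Product: 4 [2,4-bis(benzyloxy)-6-bromophenyl]methanol
Conditions: NaBH4, THF/MeOH, 0 °C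
Reagents that add atoms: none
Why: Borohydride reduction of an aromatic aldehyde; aryl bromide and benzyl ethers are inert.

Step 4
Reactants: 4 [2,4-bis(benzyloxy)-6-bromophenyl]methanol
Product: 5 1,5-bis(benzyloxy)-3-bromo-2-(bromomethyl)benzene
Conditions: PBr3, CH2Cl2, 0 °C; used without storage
Reagents that add atoms: phosphorus tribromide, BrP(Br)Br
Why: Conversion of a benzylic alcohol into the bromide through its phosphite ester; the electron-rich bromide is reactive and is taken directly into step 6.

Step 5
Reactants: 6 (R)-4-benzyl-1,3-oxazolidin-2-one; 7 (benzyloxy)acetyl chloride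
Product: 8 (R)-4-benzyl-3-[(benzyloxy)acetyl]-1,3-oxazolidin-2-one
Conditions: n-BuLi, THF, −78 °C; then 7, −78 → 0 °C
Reagents that add atoms: none
Why: N-acylation of the lithiated oxazolidinone, the standard preparation of an Evans glycolate imide.

Step 6
Reactants: 8 (R)-4-benzyl-3-[(benzyloxy)acetyl]-1,3-oxazolidin-2-one; 5 1,5-bis(benzyloxy)-3-bromo-2-(bromomethyl)benzene
Product: 10 (R)-4-benzyl-3-{(2S)-2-(benzyloxy)-3-[2,4-bis(benzyloxy)-6-bromophenyl]propanoyl}-1,3-oxazolidin-2-one, via sodium Z-enolate 9 (not isolated)
Conditions: NaHMDS, THF, −78 °C; then 5, −78 → −40 °C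
Reagents that add atoms: none
Why: Evans glycolate alkylation: the chelated sodium Z-enolate 9 is alkylated on the face opposite the benzyl group of the (R)-auxiliary, which gives the (2S) ether, the future C3 of the lower unit.

Step 7
Reactants: 10 (R)-4-benzyl-3-{(2S)-2-(benzyloxy)-3-[2,4-bis(benzyloxy)-6-bromophenyl]propanoyl}-1,3-oxazolidin-2-one
Product: 11 (2S)-2-(benzyloxy)-3-[2,4-bis(benzyloxy)-6-bromophenyl]-N-methoxy-N-methylpropanamide
Conditions: MeNHOMe·HCl, AlMe3, CH2Cl2, −10 → 0 °C; then 1 M HCl
Reagents that add atoms: N,O-dimethylhydroxylamine hydrochloride, CNOC.Cl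
Why: Weinreb transamination of the imide by the aluminium amide, which attacks the exocyclic carbonyl and releases the auxiliary for recovery; the α-centre is not enolised under these conditions.

Step 8
Reactants: 11 (2S)-2-(benzyloxy)-3-[2,4-bis(benzyloxy)-6-bromophenyl]-N-methoxy-N-methylpropanamide; 12 1-(benzyloxy)-4-bromobenzene
Product: 14 (2S)-2-(benzyloxy)-1-[4-(benzyloxy)phenyl]-3-[2,4-bis(benzyloxy)-6-bromophenyl]propan-1-one, via [4-(benzyloxy)phenyl]magnesium bromide 13 (not isolated)
Conditions: 12, Mg, THF, reflux; then 11, THF, 0 °C; aq NH4Cl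
Reagents that add atoms: none
Why: Weinreb ketone synthesis: the chelated tetrahedral adduct survives until work-up, so there is no over-addition and the ketone is not exposed to base; the hindered aryl bromide of 11 does not exchange with the Grignard reagent.

Step 9
Reactants: 14 (2S)-2-(benzyloxy)-1-[4-(benzyloxy)phenyl]-3-[2,4-bis(benzyloxy)-6-bromophenyl]propan-1-one
Product: 15 (1R,2S)-2-(benzyloxy)-1-[4-(benzyloxy)phenyl]-3-[2,4-bis(benzyloxy)-6-bromophenyl]propan-1-ol (anti)
Conditions: Zn(BH4)2, Et2O, −20 → 0 °C; aq NH4Cl
Reagents that add atoms: none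
Why: Chelation-controlled (Cram chelate) reduction: zinc bridges the ketone oxygen and the α-benzyloxy oxygen and hydride enters from the side of the α-hydrogen, giving the anti alcohol with (1R) at the future C2.

Step 10
Reactants: 16 4-(benzyloxy)-2-hydroxybenzaldehyde
Product: 17 2-(allyloxy)-4-(benzyloxy)benzaldehyde
Conditions: allyl bromide, K2CO3, DMF, rt
Reagents that add atoms: allyl bromide, C=CCBr
Why: Williamson etherification of the chelated ortho phenol; the allyl group withstands organolithium reagents and can later be removed without acid.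

Step 11
Reactants: 15 (1R,2S)-2-(benzyloxy)-1-[4-(benzyloxy)phenyl]-3-[2,4-bis(benzyloxy)-6-bromophenyl]propan-1-ol; 17 2-(allyloxy)-4-(benzyloxy)benzaldehyde
Product: 20 [2-(allyloxy)-4-(benzyloxy)phenyl]{(2R,3S)-3,5,7-tris(benzyloxy)-2-[4-(benzyloxy)phenyl]-3,4-dihydro-2H-chromen-8-yl}methanol (carbinol epimers), via aryne alkoxide 18 (not isolated), via 8-lithiochroman 19 (not isolated)
Conditions: LiTMP (from TMPH and n-BuLi, 3.5 equiv), THF, −78 → −20 °C; then 17, −78 °C; aq NH4Cl
Reagents that add atoms: none
Why: The first equivalent of amide forms the lithium alkoxide, the second removes the ring proton flanked by bromine and the C7 benzyloxy group, and loss of LiBr gives the C8–C8a aryne 18. The tethered alkoxide adds to C8a (6-exo-type closure onto the aryne, ring F) without breaking any bond to C2 or C3, so the anti pattern of 15 becomes the 2,3-trans chroman. The resulting C8 aryllithium 19, held between two oxygens, then adds to the non-enolisable aldehyde 17 and forms C8–C4. The closest known reaction type is the lithium-amide-induced aryne cyclisation of halogenated 3-arylpropanols to chromans with electrophile quench of the ortho-lithiated aryl ether. No defined stereocentre is created: the carbinol forms as both epimers, which converge on one o-quinone methide in step 16. The step needs alkoxide addition at C8a and not at C8; the tether allows only the six-membered closure, and C8a is also the aryne carbon remote from the inductively withdrawing C7 oxygen, so both factors point the same way. Metalation at C6 is disfavoured because only C8–H is activated by bromine, and the hindered amide is chosen so that it does not itself add to the aryne.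

Step 12
Reactants: 20 [2-(allyloxy)-4-(benzyloxy)phenyl]{(2R,3S)-3,5,7-tris(benzyloxy)-2-[4-(benzyloxy)phenyl]-3,4-dihydro-2H-chromen-8-yl}methanol (carbinol epimers)
Product: 21 5-(benzyloxy)-2-[hydroxy{(2R,3S)-3,5,7-tris(benzyloxy)-2-[4-(benzyloxy)phenyl]-3,4-dihydro-2H-chromen-8-yl}methyl]phenol (carbinol epimers)
Conditions: Pd(PPh3)4 (cat.), morpholine, THF, rt
Reagents that add atoms: none
Why: Tsuji–Trost deallylation: zerovalent palladium transfers the allyl group to morpholine through a π-allyl complex, and the neutral conditions leave the acid-sensitive diarylcarbinol and the benzyl ethers untouched.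

Step 13
Reactants: 22 3,4-bis(benzyloxy)benzaldehyde; 23 bis[(pinacolato)boryl]methane
Product: 24 2-{(E)-2-[3,4-bis(benzyloxy)phenyl]ethenyl}-4,4,5,5-tetramethyl-1,3,2-dioxaborolane
Conditions: 23, LiTMP (from TMPH and n-BuLi), THF, 0 °C; then 22, −78 °C → rt; aq NH4Cl
Reagents that add atoms: none
Why: Boron–Wittig olefination: the lithiated geminal bis(boronate) adds to the aldehyde and eliminates lithium pinacolborate, which gives the E-alkenylboronate.

Step 14
Reactants: 24 2-{(E)-2-[3,4-bis(benzyloxy)phenyl]ethenyl}-4,4,5,5-tetramethyl-1,3,2-dioxaborolane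
Product: 25 potassium {(E)-2-[3,4-bis(benzyloxy)phenyl]ethenyl}trifluoroborate
Conditions: KHF2, MeOH/H2O, rt
Reagents that add atoms: potassium hydrogen difluoride, [K+].[F-].F
Why: Standard conversion of a pinacol boronate into the crystalline trifluoroborate; the alkene geometry is not affected.

Step 15
Reactants: 25 potassium {(E)-2-[3,4-bis(benzyloxy)phenyl]ethenyl}trifluoroborate
Product: 26 (E)-2-[3,4-bis(benzyloxy)phenyl]ethenyl acetate
Conditions: AcOH, CuBr (cat.), DMAP (cat.), 4 Å MS, O2 (1 atm), MeCN, 60 °C
Reagents that add atoms: acetic acid, CC(=O)O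
Why: Copper-catalysed oxidative C–O coupling of an alkenyltrifluoroborate with a carboxylic acid (Chan–Lam type), which transfers the alkenyl group with retention of the E geometry.

Step 16
Reactants: 21 5-(benzyloxy)-2-[hydroxy{(2R,3S)-3,5,7-tris(benzyloxy)-2-[4-(benzyloxy)phenyl]-3,4-dihydro-2H-chromen-8-yl}methyl]phenol (carbinol epimers); 26 (E)-2-[3,4-bis(benzyloxy)phenyl]ethenyl acetate
Product: 28 (2R,3S,4S)-7-(benzyloxy)-2-[3,4-bis(benzyloxy)phenyl]-4-{(2R,3S)-3,5,7-tris(benzyloxy)-2-[4-(benzyloxy)phenyl]-3,4-dihydro-2H-chromen-8-yl}-3,4-dihydro-2H-chromen-3-yl acetate, via E-o-quinone methide 27 (not isolated)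
Conditions: 3,3'-bis(2,4,6-triisopropylphenyl)-1,1'-binaphthyl-2,2'-diyl N-triflylphosphoramide (10 mol %, used as whichever enantiomer delivers 28), 5 Å MS, CH2Cl2, −20 °C
Reagents that add atoms: none
Why: Proposed new method: the acid dehydrates 21 to the E-o-quinone methide 27, which it holds by hydrogen bonding; 26 should react as a 3,4-dialkoxystyrene, its acetoxy-bearing carbon bonding to the methide carbon (C4) while the phenolic oxygen closes on the developing benzylic cation (C2) in an asynchronous inverse-demand hetero-Diels–Alder reaction; the E alkene gives 2,3-trans, endo approach of ring B gives 2,4-cis and hence 3,4-trans, and the catalyst selects the face and so the absolute (2R,3S,4S) configuration; the closest known reaction type is the chiral Brønsted-acid-catalysed [4+2] of o-hydroxybenzhydrol-derived o-quinone methides with styrenes to cis-2,4-diarylchromans.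

Step 17
Reactants: 28 (2R,3S,4S)-7-(benzyloxy)-2-[3,4-bis(benzyloxy)phenyl]-4-{(2R,3S)-3,5,7-tris(benzyloxy)-2-[4-(benzyloxy)phenyl]-3,4-dihydro-2H-chromen-8-yl}-3,4-dihydro-2H-chromen-3-yl acetate
Product: 29 (2R,3S,4S)-7-(benzyloxy)-2-[3,4-bis(benzyloxy)phenyl]-4-{(2R,3S)-3,5,7-tris(benzyloxy)-2-[4-(benzyloxy)phenyl]-3,4-dihydro-2H-chromen-8-yl}-3,4-dihydro-2H-chromen-3-ol
Conditions: K2CO3 (cat.), MeOH/THF, rt
Reagents that add atoms: none
Why: Base-catalysed transesterification of the secondary acetate with methanol; all phenols are still benzylated, so no base-sensitive group is exposed.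

Step 18
Reactants: 29 (2R,3S,4S)-7-(benzyloxy)-2-[3,4-bis(benzyloxy)phenyl]-4-{(2R,3S)-3,5,7-tris(benzyloxy)-2-[4-(benzyloxy)phenyl]-3,4-dihydro-2H-chromen-8-yl}-3,4-dihydro-2H-chromen-3-ol
Product: 30 fisetinidol-(4α→8)-afzelechin, (2R,3S)-8-[(2R,3S,4S)-2-(3,4-dihydroxyphenyl)-3,7-dihydroxy-3,4-dihydro-2H-chromen-4-yl]-2-(4-hydroxyphenyl)-3,4-dihydro-2H-chromene-3,5,7-triol
Conditions: H2 (1 atm), Pd(OH)2/C, THF/MeOH, rt
Reagents that add atoms: none
Why: Hydrogenolysis of the seven benzyl ethers over Pearlman's catalyst, the usual neutral release of oligomeric flavan-3-ols; the C4–C8 bond and the five stereocentres are not touched.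

## Compound list

1 | 5-bromoresorcinol | Oc1cc(O)cc(Br)c1 | starting material
2 | 1,3-bis(benzyloxy)-5-bromobenzene | Brc1cc(OCc2ccccc2)cc(OCc2ccccc2)c1 | intermediate
3 | 2,4-bis(benzyloxy)-6-bromobenzaldehyde | O=Cc1c(Br)cc(OCc2ccccc2)cc1OCc1ccccc1 | intermediate
4 | [2,4-bis(benzyloxy)-6-bromophenyl]methanol | OCc1c(Br)cc(OCc2ccccc2)cc1OCc1ccccc1 | intermediate
5 | 1,5-bis(benzyloxy)-3-bromo-2-(bromomethyl)benzene | BrCc1c(Br)cc(OCc2ccccc2)cc1OCc1ccccc1 | intermediate
6 | (R)-4-benzyl-1,3-oxazolidin-2-one | O=C1OC[C@@H](Cc2ccccc2)N1 | starting material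
7 | (benzyloxy)acetyl chloride | O=C(Cl)COCc1ccccc1 | starting material
8 | (R)-4-benzyl-3-[(benzyloxy)acetyl]-1,3-oxazolidin-2-one | O=C(COCc1ccccc1)N1C(=O)OC[C@H]1Cc1ccccc1 | intermediate
9 | sodium (Z)-enolate of 8 | [Na+].[O-]/C(=C\OCc1ccccc1)N1C(=O)OC[C@H]1Cc1ccccc1 | intermediate
10 | (R)-4-benzyl-3-{(2S)-2-(benzyloxy)-3-[2,4-bis(benzyloxy)-6-bromophenyl]propanoyl}-1,3-oxazolidin-2-one | O=C([C@@H](OCc1ccccc1)Cc1c(Br)cc(OCc2ccccc2)cc1OCc1ccccc1)N1C(=O)OC[C@H]1Cc1ccccc1 | intermediate
11 | (2S)-2-(benzyloxy)-3-[2,4-bis(benzyloxy)-6-bromophenyl]-N-methoxy-N-methylpropanamide | CON(C)C(=O)[C@@H](OCc1ccccc1)Cc1c(Br)cc(OCc2ccccc2)cc1OCc1ccccc1 | intermediate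
12 | 1-(benzyloxy)-4-bromobenzene | Brc1ccc(OCc2ccccc2)cc1 | starting material
13 | [4-(benzyloxy)phenyl]magnesium bromide | Br[Mg]c1ccc(OCc2ccccc2)cc1 | intermediate
14 | (2S)-2-(benzyloxy)-1-[4-(benzyloxy)phenyl]-3-[2,4-bis(benzyloxy)-6-bromophenyl]propan-1-one | O=C(c1ccc(OCc2ccccc2)cc1)[C@@H](OCc1ccccc1)Cc1c(Br)cc(OCc2ccccc2)cc1OCc1ccccc1 | intermediate
15 | (1R,2S)-2-(benzyloxy)-1-[4-(benzyloxy)phenyl]-3-[2,4-bis(benzyloxy)-6-bromophenyl]propan-1-ol | O[C@H](c1ccc(OCc2ccccc2)cc1)[C@@H](OCc1ccccc1)Cc1c(Br)cc(OCc2ccccc2)cc1OCc1ccccc1 | intermediate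
16 | 4-(benzyloxy)-2-hydroxybenzaldehyde | O=Cc1ccc(OCc2ccccc2)cc1O | starting material
17 | 2-(allyloxy)-4-(benzyloxy)benzaldehyde | O=Cc1ccc(OCc2ccccc2)cc1OCC=C | intermediate
18 | lithium (1R,2S)-2-(benzyloxy)-1-[4-(benzyloxy)phenyl]-3-[4,6-bis(benzyloxy)-2,3-didehydrophenyl]propan-1-olate (C8–C8a aryne) | [Li+].[O-][C@H](c1ccc(OCc2ccccc2)cc1)[C@@H](OCc1ccccc1)CC1=C(OCc2ccccc2)C=C(OCc2ccccc2)C#C1 | intermediate
19 | {(2R,3S)-3,5,7-tris(benzyloxy)-2-[4-(benzyloxy)phenyl]-3,4-dihydro-2H-chromen-8-yl}lithium | c1ccccc1COc1ccc([C@H]2Oc3c(c(OCc4ccccc4)cc(OCc4ccccc4)c3[Li])C[C@@H]2OCc2ccccc2)cc1 | intermediate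
20 | [2-(allyloxy)-4-(benzyloxy)phenyl]{(2R,3S)-3,5,7-tris(benzyloxy)-2-[4-(benzyloxy)phenyl]-3,4-dihydro-2H-chromen-8-yl}methanol (carbinol epimers) | c1ccccc1COc1ccc([C@H]2Oc3c(c(OCc4ccccc4)cc(OCc4ccccc4)c3C(O)c3ccc(OCc4ccccc4)cc3OCC=C)C[C@@H]2OCc2ccccc2)cc1 | intermediate
21 | 5-(benzyloxy)-2-[hydroxy{(2R,3S)-3,5,7-tris(benzyloxy)-2-[4-(benzyloxy)phenyl]-3,4-dihydro-2H-chromen-8-yl}methyl]phenol (carbinol epimers) | c1ccccc1COc1ccc([C@H]2Oc3c(c(OCc4ccccc4)cc(OCc4ccccc4)c3C(O)c3ccc(OCc4ccccc4)cc3O)C[C@@H]2OCc2ccccc2)cc1 | intermediate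
22 | 3,4-bis(benzyloxy)benzaldehyde | O=Cc1ccc(OCc2ccccc2)c(OCc2ccccc2)c1 | starting material
23 | bis[(pinacolato)boryl]methane | CC1(C)OB(CB2OC(C)(C)C(C)(C)O2)OC1(C)C | starting material
24 | 2-{(E)-2-[3,4-bis(benzyloxy)phenyl]ethenyl}-4,4,5,5-tetramethyl-1,3,2-dioxaborolane | CC1(C)OB(/C=C/c2ccc(OCc3ccccc3)c(OCc3ccccc3)c2)OC1(C)C | intermediate
25 | potassium {(E)-2-[3,4-bis(benzyloxy)phenyl]ethenyl}trifluoroborate | [K+].F[B-](F)(F)/C=C/c1ccc(OCc2ccccc2)c(OCc2ccccc2)c1 | intermediate
26 | (E)-2-[3,4-bis(benzyloxy)phenyl]ethenyl acetate | CC(=O)O/C=C/c1ccc(OCc2ccccc2)c(OCc2ccccc2)c1 | intermediate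
27 | (6E)-3-(benzyloxy)-6-({(2R,3S)-3,5,7-tris(benzyloxy)-2-[4-(benzyloxy)phenyl]-3,4-dihydro-2H-chromen-8-yl}methylidene)cyclohexa-2,4-dien-1-one | c1ccccc1COc1ccc([C@H]2Oc3c(c(OCc4ccccc4)cc(OCc4ccccc4)c3/C=C3/C(=O)C=C(OCc4ccccc4)C=C3)C[C@@H]2OCc2ccccc2)cc1 | intermediate
28 | (2R,3S,4S)-7-(benzyloxy)-2-[3,4-bis(benzyloxy)phenyl]-4-{(2R,3S)-3,5,7-tris(benzyloxy)-2-[4-(benzyloxy)phenyl]-3,4-dihydro-2H-chromen-8-yl}-3,4-dihydro-2H-chromen-3-yl acetate | c1ccccc1COc1ccc([C@H]2Oc3c(c(OCc4ccccc4)cc(OCc4ccccc4)c3[C@@H]3c4ccc(OCc5ccccc5)cc4O[C@H](c4ccc(OCc5ccccc5)c(OCc5ccccc5)c4)[C@H]3OC(C)=O)C[C@@H]2OCc2ccccc2)cc1 | intermediate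
29 | (2R,3S,4S)-7-(benzyloxy)-2-[3,4-bis(benzyloxy)phenyl]-4-{(2R,3S)-3,5,7-tris(benzyloxy)-2-[4-(benzyloxy)phenyl]-3,4-dihydro-2H-chromen-8-yl}-3,4-dihydro-2H-chromen-3-ol | c1ccccc1COc1ccc([C@H]2Oc3c(c(OCc4ccccc4)cc(OCc4ccccc4)c3[C@@H]3c4ccc(OCc5ccccc5)cc4O[C@H](c4ccc(OCc5ccccc5)c(OCc5ccccc5)c4)[C@H]3O)C[C@@H]2OCc2ccccc2)cc1 | intermediate
30 | fisetinidol-(4α→8)-afzelechin | Oc1ccc([C@H]2Oc3c(c(O)cc(O)c3[C@@H]3c4ccc(O)cc4O[C@H](c4ccc(O)c(O)c4)[C@H]3O)C[C@@H]2O)cc1 | target

## Step count and risks

Total: 18 steps. Longest linear sequence: 13 steps (steps 1–4, 6–9, 11, 12, 16–18).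

**Step 16 (bears the label "Proposed new method:").**
- What may go wrong: the polarity of the alkene may be reversed, with the enol ester oxygen and not the aryl group steering bond formation, which would give the 2-acetoxy-3-aryl connectivity. The catalyst may discriminate the faces poorly against the resident chirality of the lower unit. The very electron-rich o-quinone methide may oligomerise before it is intercepted.
- Fallback, from 21 and aldehyde 22, returning at 29: aldehyde 22 is homologated with dimethyl (1-diazo-2-oxopropyl)phosphonate and K2CO3 in methanol (Ohira–Bestmann) to 4-ethynyl-1,2-bis(benzyloxy)benzene F1. Acid-promoted [4+2] of the o-quinone methide from 21 with this arylalkyne should give the 2,4-diaryl-4H-chromene F2, in which the regiochemistry is dictated by the aryl-stabilised vinyl cation alone. Hydroboration–oxidation (BH3·SMe2, then NaBO3) then places boron on C3 and hydrogen on C2 from the face opposite the C4 aryl group, which gives the 2,3-trans-3,4-trans alcohol 29 directly. In this fallback C4 is formed without reliable external control, so the two C4 epimers, which are diastereomers because of the lower unit, would have to be separated.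

**Step 11 (key step).**
- What may go wrong: the C8 aryllithium may be protonated by tetramethylpiperidine before the aldehyde is added. The amide may add to the aryne in competition with the alkoxide. Benzylic metalation of the benzyl ethers may be followed by Wittig rearrangement on warming.
- Fallback, from 15, returning at 20: the two events are separated. The aryne cyclisation of 15 is run as above and quenched with a proton source to give (2R,3S)-3,5,7-tris(benzyloxy)-2-[4-(benzyloxy)phenyl]chroman F3. This is brominated with NBS in CH2Cl2 at the position known to react first in 5,7-di-O-benzyl flavan-3-ols, giving the 8-bromo compound F4. Bromine–lithium exchange with n-BuLi at −78 °C in the absence of any amine regenerates 19, which is added to 17 to give 20.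

**Step 6.**
- What may go wrong: the glycolate enolate may decompose faster than it is alkylated by the di-ortho-substituted bromide, and the electron-rich bromide may ionise and self-alkylate.
- Fallback, from aldehyde 3, returning at 11: the C3–C4 bond is made by aldol addition instead of alkylation. Commercial (S)-4-benzyl-1,3-oxazolidin-2-one is acylated with 7 to the enantiomeric imide (S)-4-benzyl-3-[(benzyloxy)acetyl]-1,3-oxazolidin-2-one F5. Its dibutylboron enolate (Bu2BOTf, Et3N) adds to 3 to give the Evans syn aldol adduct (S)-4-benzyl-3-{(2S,3R)-2-(benzyloxy)-3-[2,4-bis(benzyloxy)-6-bromophenyl]-3-hydroxypropanoyl}-1,3-oxazolidin-2-one F6. The boron aldol installs the new bond from the enolate face opposite to that of the chelated alkylation, which is why the other auxiliary enantiomer is used. Ionic deoxygenation of the activated benzylic carbinol (Et3SiH, CF3CO2H) gives (S)-4-benzyl-3-{(2S)-2-(benzyloxy)-3-[2,4-bis(benzyloxy)-6-bromophenyl]propanoyl}-1,3-oxazolidin-2-one F7, and the transamination of step 7 then gives 11.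

**Step 18.**
- What may go wrong: hydrogenolytic opening of the benzylic C2–O1 bonds may compete with debenzylation, the last benzyl ethers may be removed incompletely, and the free polyphenol may oxidise in air during isolation.
- Fallback, from 29, returning at 30: Lewis-acid debenzylation with BCl3 and pentamethylbenzene as cation scavenger in CH2Cl2 at −78 °C. The 5-deoxy upper unit makes the interflavan bond comparatively resistant to acid. No new compound is made.

## Further compounds

F1 | step 16 | 4-ethynyl-1,2-bis(benzyloxy)benzene | C#Cc1ccc(OCc2ccccc2)c(OCc2ccccc2)c1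
F2 | step 16 | (4S)-7-(benzyloxy)-2-[3,4-bis(benzyloxy)phenyl]-4-{(2R,3S)-3,5,7-tris(benzyloxy)-2-[4-(benzyloxy)phenyl]-3,4-dihydro-2H-chromen-8-yl}-4H-chromene (desired C4 epimer) | c1ccccc1COc1ccc([C@H]2Oc3c(c(OCc4ccccc4)cc(OCc4ccccc4)c3[C@@H]3c4ccc(OCc5ccccc5)cc4OC(c4ccc(OCc5ccccc5)c(OCc5ccccc5)c4)=C3)C[C@@H]2OCc2ccccc2)cc1
F3 | step 11 | (2R,3S)-3,5,7-tris(benzyloxy)-2-[4-(benzyloxy)phenyl]-3,4-dihydro-2H-chromene (tetra-O-benzylafzelechin) | c1ccccc1COc1ccc([C@H]2Oc3c(c(OCc4ccccc4)cc(OCc4ccccc4)c3)C[C@@H]2OCc2ccccc2)cc1
F4 | step 11 | (2R,3S)-3,5,7-tris(benzyloxy)-2-[4-(benzyloxy)phenyl]-8-bromo-3,4-dihydro-2H-chromene | c1ccccc1COc1ccc([C@H]2Oc3c(c(OCc4ccccc4)cc(OCc4ccccc4)c3Br)C[C@@H]2OCc2ccccc2)cc1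
F5 | step 6 | (S)-4-benzyl-3-[(benzyloxy)acetyl]-1,3-oxazolidin-2-one | O=C(COCc1ccccc1)N1C(=O)OC[C@@H]1Cc1ccccc1
F6 | step 6 | (S)-4-benzyl-3-{(2S,3R)-2-(benzyloxy)-3-[2,4-bis(benzyloxy)-6-bromophenyl]-3-hydroxypropanoyl}-1,3-oxazolidin-2-one | O=C([C@@H](OCc1ccccc1)[C@H](O)c1c(Br)cc(OCc2ccccc2)cc1OCc1ccccc1)N1C(=O)OC[C@@H]1Cc1ccccc1
F7 | step 6 | (S)-4-benzyl-3-{(2S)-2-(benzyloxy)-3-[2,4-bis(benzyloxy)-6-bromophenyl]propanoyl}-1,3-oxazolidin-2-one | O=C([C@@H](OCc1ccccc1)Cc1c(Br)cc(OCc2ccccc2)cc1OCc1ccccc1)N1C(=O)OC[C@@H]1Cc1ccccc1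
F0 | step 18 | none | none
A1 | alternative 1 | benzannulation product: 3-(benzyloxy)-2-{[(4S,5S)-5-(4-benzyloxyphenyl)-2,2-dimethyl-1,3-dioxolan-4-yl]methyl}-6-{(2R,3S,4S)-3,7-bis(benzyloxy)-2-[3,4-bis(benzyloxy)phenyl]-3,4-dihydro-2H-chromen-4-yl}-5-(triisopropylsilyloxy)phenol | Oc1c(C[C@@H]2OC(C)(C)O[C@H]2c2ccc(OCc9ccccc9)cc2)c(OCc9ccccc9)cc(O[Si](C(C)C)(C(C)C)C(C)C)c1[C@@H]3c4ccc(OCc9ccccc9)cc4O[C@H](c4ccc(OCc9ccccc9)c(OCc9ccccc9)c4)[C@H]3OCc9ccccc9
A2 | alternative 1 | siloxyalkyne: triisopropylsilyl ynol ether of 4-ethynyl-3,7-bis(benzyloxy)-2-[3,4-bis(benzyloxy)phenyl]chroman (upper unit, 2,3-trans-3,4-trans) | CC(C)[Si](OC#C[C@@H]1c2ccc(OCc3ccccc3)cc2O[C@H](c2ccc(OCc3ccccc3)c(OCc3ccccc3)c2)[C@H]1OCc1ccccc1)(C(C)C)C(C)C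
A3 | alternative 1 | cyclobutenone: 3-(benzyloxy)-4-{[(4S,5S)-5-(4-benzyloxyphenyl)-2,2-dimethyl-1,3-dioxolan-4-yl]methyl}cyclobut-2-en-1-one | O=C1C=C(OCc2ccccc2)C1C[C@@H]1OC(C)(C)O[C@H]1c1ccc(OCc2ccccc2)cc1
A4 | alternative 2 | metathesis product: 4-(tetra-O-benzylafzelechin-8-yl)-7-(benzyloxy)-2-[3,4-bis(benzyloxy)phenyl]-2H-chromene | c9ccccc9COc1ccc([C@H]2Oc3c(c(OCc9ccccc9)cc(OCc9ccccc9)c3C3=C[C@@H](c4ccc(OCc9ccccc9)c(OCc9ccccc9)c4)Oc4cc(OCc9ccccc9)ccc43)C[C@@H]2OCc9ccccc9)cc1
A5 | alternative 2 | diene: 8-{1-[4-(benzyloxy)-2-({1-[3,4-bis(benzyloxy)phenyl]prop-2-en-1-yl}oxy)phenyl]ethenyl}-tetra-O-benzylafzelechin | c9ccccc9COc1ccc([C@H]2Oc3c(c(OCc9ccccc9)cc(OCc9ccccc9)c3C(=C)c3ccc(OCc9ccccc9)cc3O[C@@H](C=C)c3ccc(OCc9ccccc9)c(OCc9ccccc9)c3)C[C@@H]2OCc9ccccc9)cc1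
A6 | alternative 3 | cyclisation product: hepta-O-benzyl fisetinidol-(4α→8)-afzelechin with free lower 3-hydroxyl | c9ccccc9COc1ccc([C@H]2Oc3c(c(OCc9ccccc9)cc(OCc9ccccc9)c3[C@@H]3c4ccc(OCc9ccccc9)cc4O[C@H](c4ccc(OCc9ccccc9)c(OCc9ccccc9)c4)[C@H]3OCc9ccccc9)C[C@@H]2O)cc1
A7 | alternative 3 | epoxy aryl ether: 3,5-bis(benzyloxy)-2-(tri-O-benzyl-3-O-benzylfisetinidol-4-yl)phenyl ether of (4-benzyloxyphenyl)(oxiran-2-yl)methanol | c9ccccc9COc1ccc([C@@H](Oc3cc(OCc9ccccc9)cc(OCc9ccccc9)c3[C@@H]3c4ccc(OCc9ccccc9)cc4O[C@H](c4ccc(OCc9ccccc9)c(OCc9ccccc9)c4)[C@H]3OCc9ccccc9)[C@@H]2CO2)cc1
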